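# Total synthesis proposal for CNP0323189.1 (compound 20)

## Analysis of the target

Compound 20 is a sesquiterpene lactone of the 2,3-seco-germacranolide type, and germacrane numbering is used throughout. Ring A is the α-methylene-γ-butyrolactone O–C6–C7–C11(=C13H2)–C12(=O); C6 bears the (E)-C5H=C4(C15H3)–C3H2–OAc arm, and C7 bears the chain C8H(O-methacryloyl)–C9H2–C10(C14H3)=C1H–C2H2–OH with an E alkene. The three stereocentres C6, C7 and C8 are contiguous and all R. C5 and C8 are trans on ring A, and in the zigzag C9–C8–C7–C6 the oxygen on C8 and C11 lie on opposite sides. C8 lies outside the ring, so its relation to C7 must come from acyclic stereocontrol.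

The sensitive groups are:
- two polymerisable Michael acceptors (C11=C13 and the methacrylate);
- two allylic C–O ester bonds (C6–O and C3–O) that flank the same C5=C4 alkene;
- a second oxygen (O8) that is γ to C12 and can take over the lactone.

Three similar oxygens end in three different states: O2 free, O3 acetylated, O8 methacryloylated.

The plan rests on one feature. Once C11, C12, C13 and the ring oxygen are taken away, the other twelve carbons form one unbranched chain C2–C1–C10–C9–C8–C7–C6–C5–C4–C3 (plus methyls C14 and C15). The two bonds that fasten the acrylate unit to this chain, C7–C11 and C6–O, sit on neighbouring carbons directly beside C5=C4. That pattern is the footprint of a 1,2-carbo-oxygenation of a C7=C6–C5=C4 diene, so ring A with C6 and C7 can be laid onto a linear precursor whose only stereocentre is C8. The hard part is to let C8 alone dictate C7 and C6 while both E-trisubstituted alkenes and the oxygen pattern are kept with few protecting-group steps.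

## Retrosynthetic reasoning

**20 ⇒ 19 (O2–Si).** The free primary allylic alcohol is released last. O2 must stay masked while O8 is acylated, and a bulky silyl ether can be removed under slightly acidic fluoride conditions that leave both esters and both Michael acceptors alone.

**19 ⇒ 18 ⇒ 17 (O8–acyl, then O8–Si).** The methacrylate is put on after ring A exists. Before that point O8 is allylic to the diene, so an ester there would ionise on palladium and the methacrylate alkene would compete for insertion. A bulky silyl ether on O8 is inert and also serves as the steric control element of the key step. The forward steps have to free O8 selectively beside the O2 silyl ether and acylate it before the lactone can move from O6 to O8.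

**17 ⇒ 14 + 15 (C7–C11 and C6–O, key disconnection).** Both bonds that hold C11–C13 on the chain are cut at once. This removes ring A, two of the three stereocentres and the last three carbons, and leaves a linear trienyl acetate 14 with one stereocentre and the commercial acid 15. Cutting here uses the C5=C4 alkene of the target as the remnant of a diene, and it lets the O3 acetate travel in its final form. The forward reaction, a palladium-catalysed (3+2) heteroannulation, has to add C11 to C7 and not to C4, choose one face of C7=C6 under the influence of C8, and close the ring at C6 trans to C8.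

**14 ⇒ 9 + 13 (C5–C6).** The diene is cut at its central sp2–sp2 bond. Each half brings one alkene of defined geometry, and the acetate enters only after all organometallic steps on the other half are done. The forward Heck reaction has to form the E C6=C7 alkene and keep the geometry of 13.

**13 ⇒ 12 ⇒ 10 (O3–acyl; C4–C15 and C5–I).** Syn methylmetalation of the alkyne of 10 followed by iodination fixes the E geometry of C4=C5 in one operation. Acetylation gives the final O3 state.

**9 ⇒ 7 ⇒ 4 (two O–Si bonds; C10–C14 and C1–C2).** The two hydroxyl groups of 7 differ as primary and secondary, so they can be told apart in one flask. The whole C10(C14)=C1–C2–O unit comes from the terminal alkyne of 4 by syn methylmetalation and C1 trapping, which sets the second E alkene.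

**4 ⇒ 1 + 2 (C8–C9).** The only stereocentre that needs an external source of chirality is made by catalytic asymmetric propargylation of 1 with 2, both commercial.

## Alternatives that were turned down

**Alternative 1:** the textbook cut, C6–C7 plus the acyl C12–O6 bond. In the forward sense the allylic bromide A1 is converted into its zinc, indium or chromium reagent and added to the enal A2, and lactonisation would give 17.
- A1 already holds C8 and the complete acrylate, and it needs a longer linear sequence than 14.
- C7 would depend on two selectivities at once: the simple diastereoselection of the allylmetal and its facial bias next to C8.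
- A2 offers acidic γ-hydrogens and an allylic acetate to a reducing metal.
- The key step closes no ring by itself.
- This is also the route most chemists would draw first.

**Alternative 2:** cut C6–O and C3–O together. Divalent-palladium-catalysed 1,4-acetoxylactonisation (quinone oxidant, acetic acid) of the 4,6-dienoic acid A3 would give 19 directly, with the acetate installed by the key step.
- A3 keeps the whole carbon skeleton and both C7 and C8.
- C7 in A3 is a doubly allylic methine between an acrylic acid and a diene, so it is prone to slip into conjugation.
- No short stereocontrolled access to such a centre is apparent, so the precursor costs more than the step wins.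
- Kinetic closure of 3-substituted 4-enoic acids gives no firm bias for the trans ring.

**Alternative 3:** three components around ring A, cutting C6–C7, C11–C12 and C12–O6. The allene A4, CO2 and A2 are joined on stoichiometric Ni(cod)2 with DBU (carboxylation at C11, then allyl transfer from C7 to the aldehyde), and acid work-up would close ring A to 17.
- It needs a full equivalent of zerovalent nickel.
- The allylic acetate of A2 is itself a substrate for oxidative addition.
- DBU can deconjugate A2.
- Nothing in A4 controls the face of C7.
- A4 needs extra steps for the allene.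

Key step: step 7

Assumption: the sense of induction of (R)-TRIP with acrolein is taken to be the one usual for this catalyst class (attack on the Re face). The antipodal catalyst is equally available if the sense should be opposite.

## Route

Step 1
Reactants: 1 acrolein; 2 allenylboronic acid pinacol ester
Product: 4 (3R)-hex-1-en-5-yn-3-ol, via pinacol borate ester 3 (not isolated)
Conditions: (R)-TRIP [(R)-3,3'-bis(2,4,6-triisopropylphenyl)-1,1'-binaphthyl-2,2'-diyl hydrogen phosphate, 5–10 mol %], 4 Å MS, toluene, −20 °C; then H2O
Reagents that add atoms: none
Why: Chiral-phosphoric-acid-catalysed allenylboration (asymmetric propargylation); the acid binds a boronate oxygen and the formyl hydrogen, so the closed six-membered SE2' transition state should deliver C9 to the Re face of 1 and set C8 as R. Attack through the γ-carbon of the allenyl unit gives only the homopropargylic skeleton.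

Step 2
Reactants: 4 (3R)-hex-1-en-5-yn-3-ol
Product: 7 (2E,5R)-3-methylhepta-2,6-diene-1,5-diol, via alkenylalane 5 (not isolated), via lithium alanate 6 (not isolated)
Conditions: Me3Al (4 equiv), Cp2ZrCl2 (0.25 equiv), CH2Cl2, 0 °C to rt; n-BuLi, hexane/THF, −78 to 0 °C; (CH2O)n, rt; aq. Rochelle salt
Reagents that add atoms: trimethylaluminium C[Al](C)C; formaldehyde (as paraformaldehyde) C=O
Why: Negishi zirconium-catalysed methylalumination; syn addition of Me–Al to the terminal alkyne puts C14 on C10 and aluminium on C1, which fixes the E geometry, and the alanate adds to formaldehyde with retention. The hydroxyl group is masked in the flask as its aluminium alkoxide, and the monosubstituted alkene should react far more slowly than the alkyne.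

Step 3
Reactants: 7 (2E,5R)-3-methylhepta-2,6-diene-1,5-diol
Product: 9 (3R,5E)-7-(tert-butyldiphenylsilyloxy)-5-methyl-3-(triethylsilyloxy)hepta-1,5-diene, via mono-TBDPS ether 8 (not isolated)
Conditions: TBDPSCl (1.0 equiv), imidazole, CH2Cl2, 0 °C; then TESCl, 0 °C to rt
Reagents that add atoms: tert-butyldiphenylsilyl chloride CC(C)(C)[Si](Cl)(c1ccccc1)c1ccccc1; triethylsilyl chloride CC[Si](Cl)(CC)CC
Why: Sequential silylation in one flask; the bulky chloride should take only the primary O2, after which the smaller chloride caps the secondary O8. The pair is chosen so that O8 can later be freed by acid beside the much more stable O2 ether.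

Step 4
Reactants: 10 propargyl alcohol
Product: 12 (E)-3-iodo-2-methylprop-2-en-1-ol, via alkenylalane 11 (not isolated)
Conditions: Me3Al (3 equiv), Cp2ZrCl2 (0.25 equiv), CH2Cl2, 0 °C to rt; I2, THF, −30 °C; aq. K2CO3
Reagents that add atoms: trimethylaluminium C[Al](C)C; iodine II
Why: Negishi methylalumination followed by iodinolysis with retention; syn addition places C15 and the metal cis, so iodine ends up trans to C3 (E).

Step 5
Reactants: 12 (E)-3-iodo-2-methylprop-2-en-1-ol
Product: 13 (E)-3-iodo-2-methylprop-2-en-1-yl acetate
Conditions: Ac2O, pyridine, DMAP (cat.), CH2Cl2, 0 °C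
Reagents that add atoms: acetic anhydride CC(=O)OC(C)=O
Why: Standard DMAP-catalysed acetylation of a primary alcohol; O3 reaches its final state here and needs no further step.

Step 6
Reactants: 9 (3R,5E)-7-(tert-butyldiphenylsilyloxy)-5-methyl-3-(triethylsilyloxy)hepta-1,5-diene; 13 (E)-3-iodo-2-methylprop-2-en-1-yl acetate
Product: 14 (2E,4E,6R,8E)-10-(tert-butyldiphenylsilyloxy)-2,8-dimethyl-6-(triethylsilyloxy)deca-2,4,8-trien-1-yl acetate
Conditions: Pd(OAc)2 (5 mol %), Ag2CO3, DMF, rt to 40 °C, dark
Reagents that add atoms: none
Why: Heck reaction under Jeffery silver-salt conditions, the known way from alkenyl iodides and allylic alcohol derivatives to conjugated dienes. The alkenylpalladium adds to the terminal C6, syn β-hydride loss gives the E C6=C7 alkene, and the geometry of 13 is retained. The phosphine-free, halide-free catalyst should insert into C–I much faster than it ionises the allylic acetate.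

Step 7
Reactants: 14 (2E,4E,6R,8E)-10-(tert-butyldiphenylsilyloxy)-2,8-dimethyl-6-(triethylsilyloxy)deca-2,4,8-trien-1-yl acetate; 15 2-bromoacrylic acid
Product: 17 (E)-3-[(2R,3S)-3-{(1R,3E)-5-(tert-butyldiphenylsilyloxy)-3-methyl-1-(triethylsilyloxy)pent-3-en-1-yl}-4-methylidene-5-oxooxolan-2-yl]-2-methylprop-2-en-1-yl acetate (germacrane numbering 6R,7S,8R), via oxapalladacycle 16 (not isolated)
Conditions: Pd(OAc)2 (10 mol %), Ag2CO3 (1.2 equiv), 15 (2 equiv, slow addition), DMF, 50 °C
Reagents that add atoms: none
Why: Proposed new method: zerovalent palladium inserts into the C–Br bond of 15, and the 1-carboxyvinylpalladium species binds the C7=C6 end of the s-trans diene and inserts syn, with C11 going to C7 because the other diene terminus C4 is fully substituted; this leaves an allyl unit over C6–C5–C4 that is chelated by the carboxylate (drawn as its σ-form 16). The closest known reaction type is the Larock heteroannulation of 1,3-dienes by 2-haloacrylic and 2-iodobenzoic acids, which is established for terminal and cyclic dienes but not for an acyclic, internally substituted diene with an allylic stereocentre and an allylic acetate, hence the label. Ring A closes by C6–O reductive elimination from the six-membered chelate, a 5-exo closure on the allyl unit, whereas closure at C4 would need a seven-membered ring at a fully substituted carbon. C7 is set in the insertion: with C8–H eclipsing C7=C6 (least A(1,3) strain) the OTES group covers one face, so palladium and C11 should arrive anti to it, the same sense as other additions to allylic ethers, which gives O8 and C11 anti as in 20. C6 is set by delivery of the bound carboxylate on the palladium-bearing face, the path that gives cis-fused products from cyclic dienes in this reaction class; this is a net syn addition across the E alkene, so C5 and C8 should end up trans on the ring, which is also the less strained arrangement. The E geometry of C5=C4 is carried over from 14, because the allyl unit is trapped intramolecularly before it can rotate through its tertiary σ-form. The step needs three chemoselectivities: survival of the C3 acetate (no phosphine, silver salt, and excess 15 keep palladium in its divalent resting state), no Diels–Alder reaction of 15 (the Z-methyl C15 keeps the diene out of the s-cis form), and an untouched C10=C1 alkene (trisubstituted, so inert to insertion).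

Step 8
Reactants: 17 TES-protected lactone
Product: 18 (E)-3-[(2R,3R)-3-{(1R,3E)-5-(tert-butyldiphenylsilyloxy)-1-hydroxy-3-methylpent-3-en-1-yl}-4-methylidene-5-oxooxolan-2-yl]-2-methylprop-2-en-1-yl acetate
Conditions: AcOH/THF/H2O (3:1:1), 0 °C to rt
Reagents that add atoms: none
Why: Acid hydrolysis of silyl ethers, in which a triethylsilyl ether is cleaved orders of magnitude faster than a tert-butyldiphenylsilyl ether. The weakly acidic, non-nucleophilic medium leaves the acetate and the exo-methylene lactone alone, and the trans 6,12-lactone should be more stable than the cis 8,12-isomer. No stereocentre is touched; the descriptor of C7 changes only through priorities.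

Step 9
Reactants: 18 C8 alcohol
Product: 19 (1R,3E)-1-{(2R,3R)-2-[(1E)-3-acetoxy-2-methylprop-1-en-1-yl]-4-methylidene-5-oxooxolan-3-yl}-5-(tert-butyldiphenylsilyloxy)-3-methylpent-3-en-1-yl 2-methylprop-2-enoate
Conditions: methacrylic anhydride, Et3N, DMAP (cat.), CH2Cl2, 0 °C to rt
Reagents that add atoms: methacrylic anhydride C=C(C)C(=O)OC(=O)C(C)=C
Why: DMAP-catalysed acylation of the only free hydroxyl group, with retention at C8; the anhydride avoids the HCl and ketene side paths of the acid chloride.

Step 10
Reactants: 19 TBDPS-protected target
Product: 20 (1R,3E)-1-{(2R,3R)-2-[(1E)-3-acetoxy-2-methylprop-1-en-1-yl]-4-methylidene-5-oxooxolan-3-yl}-5-hydroxy-3-methylpent-3-en-1-yl 2-methylprop-2-enoate (CNP0323189.1)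
Conditions: HF·pyridine, pyridine, THF, 0 °C to rt
Reagents that add atoms: none
Why: Fluoride cleavage of the Si–O bond in a buffered, slightly acidic medium, so that no alkoxide or basic fluoride can add to the two Michael acceptors or move the acyl groups.

## Compound list

1 | acrolein | C=CC=O | starting material
2 | allenylboronic acid pinacol ester | C=C=CB1OC(C)(C)C(C)(C)O1 | starting material
3 | (3R)-hex-1-en-5-yn-3-yl pinacol borate | CC1(C)OB(O[C@H](CC#C)C=C)OC1(C)C | intermediate
4 | (3R)-hex-1-en-5-yn-3-ol | O[C@H](CC#C)C=C | intermediate
5 | (E)-alkenyl(dimethyl)alane, O8 as dimethylaluminium alkoxide | C[Al](C)O[C@H](C/C(C)=C/[Al](C)C)C=C | intermediate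
6 | lithium butyl(dimethyl)alkenylalanate derived from 5 | C[Al](C)O[C@H](C/C(C)=C/[Al-](C)(C)CCCC)C=C.[Li+] | intermediate
7 | (2E,5R)-3-methylhepta-2,6-diene-1,5-diol | O[C@H](C/C(C)=C/CO)C=C | intermediate
8 | (3R,5E)-7-(tert-butyldiphenylsilyloxy)-5-methylhepta-1,5-dien-3-ol | O[C@H](C/C(C)=C/CO[Si](c1ccccc1)(c1ccccc1)C(C)(C)C)C=C | intermediate
9 | (3R,5E)-7-(tert-butyldiphenylsilyloxy)-5-methyl-3-(triethylsilyloxy)hepta-1,5-diene | CC[Si](CC)(CC)O[C@H](C/C(C)=C/CO[Si](c1ccccc1)(c1ccccc1)C(C)(C)C)C=C | intermediate
10 | propargyl alcohol | C#CCO | starting material
11 | (E)-alkenyl(dimethyl)alane from 10, oxygen as dimethylaluminium alkoxide | C[Al](C)OC/C(C)=C/[Al](C)C | intermediate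
12 | (E)-3-iodo-2-methylprop-2-en-1-ol | OC/C(C)=C/I | intermediate
13 | (E)-3-iodo-2-methylprop-2-en-1-yl acetate | CC(=O)OC/C(C)=C/I | intermediate
14 | (2E,4E,6R,8E)-10-(tert-butyldiphenylsilyloxy)-2,8-dimethyl-6-(triethylsilyloxy)deca-2,4,8-trien-1-yl acetate | CC[Si](CC)(CC)O[C@H](C/C(C)=C/CO[Si](c1ccccc1)(c1ccccc1)C(C)(C)C)/C=C/C=C(\C)COC(C)=O | intermediate
15 | 2-bromoacrylic acid | C=C(Br)C(=O)O | starting material
16 | six-membered oxapalladacycle, σ-allyl form (Pd bound to C6 and to the carboxylate oxygen, further ligands omitted) | CC[Si](CC)(CC)O[C@H](C/C(C)=C/CO[Si](c2ccccc2)(c2ccccc2)C(C)(C)C)[C@H]1C(=C)C(=O)O[Pd][C@@H]1/C=C(\C)COC(C)=O | intermediate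
17 | TES/TBDPS-protected lactone (6R,7S,8R) | CC[Si](CC)(CC)O[C@H](C/C(C)=C/CO[Si](c2ccccc2)(c2ccccc2)C(C)(C)C)[C@H]1C(=C)C(=O)O[C@@H]1/C=C(\C)COC(C)=O | intermediate
18 | C8 alcohol (6R,7R,8R) | O[C@H](C/C(C)=C/CO[Si](c2ccccc2)(c2ccccc2)C(C)(C)C)[C@H]1C(=C)C(=O)O[C@@H]1/C=C(\C)COC(C)=O | intermediate
19 | O2-TBDPS ether of the target (6R,7R,8R) | C=C(C)C(=O)O[C@H](C/C(C)=C/CO[Si](c2ccccc2)(c2ccccc2)C(C)(C)C)[C@H]1C(=C)C(=O)O[C@@H]1/C=C(\C)COC(C)=O | intermediate
20 | CNP0323189.1 (6R,7R,8R) | C=C(C)C(=O)O[C@H](C/C(C)=C/CO)[C@H]1C(=C)C(=O)O[C@@H]1/C=C(\C)COC(C)=O | target

## Step count and least certain steps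

Total step count: 10. Longest linear sequence: 8 (steps 1, 2, 3, 6, 7, 8, 9, 10).

**Step 7 (key step, labelled as a proposed new method).**
What may go wrong:
- Insertion into the internal, 1,4-substituted diene may be slower than the self-consumption of 15 (oligomerisation, dehydrobromination) or than ionisation of the dienylic C3 acetate by zerovalent palladium.
- The facial bias exerted by C8 may be incomplete.
- Outer-sphere attack of the carboxylate may erode the trans selectivity.
- β-Hydride loss from C7 may compete with ring closure.

Fallback: setting out from 14, the same two bonds are made by a radical–polar crossover with known chemistry. Carbolactonisation with malonic acid and Mn(OAc)3 (trivalent manganese, KOAc, AcOH, room temperature) adds the malonyl radical to C7. The allyl radical is then oxidised, and the cation is closed at C6 to give the α-carboxy lactone F1 (mixture at C11, of no consequence). Decarboxylative Mannich methylenation (aqueous formaldehyde, Et2NH, then NaOAc/AcOH) comes back to the route at 17.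

**Step 1.**
What may go wrong: the small, unhindered aldehyde may be bound too loosely in the chiral pocket, giving insufficient face discrimination, and acrolein may oligomerise under acid catalysis.

Fallback: setting out from 1, a zinc Barbier reaction with propargyl bromide (THF/aq. NH4Cl) gives racemic hex-1-en-5-yn-3-ol F2. A Sharpless kinetic resolution follows (Ti(OiPr)4, L-(+)-diisopropyl tartrate, t-BuOOH, 4 Å MS, CH2Cl2, −20 °C, run to slightly over half conversion). It consumes the S enantiomer as the erythro epoxy alcohol F3 and leaves the slow-reacting R enantiomer, which comes back to the route at 4.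

**Step 6.**
What may go wrong: β-hydride loss towards C8 (enol ether formation), migration of the new double bonds through palladium hydride re-addition, a second insertion into the product diene, or ionisation of the allylic acetate.

Fallback: setting out from 9, cross metathesis with vinylboronic acid pinacol ester (second-generation Hoveyda–Grubbs catalyst, CH2Cl2, 40 °C) gives the (E)-alkenylboronate F4. Suzuki coupling of F4 with 13 (Pd(dppf)Cl2, K3PO4, THF/H2O, rt) comes back to the route at 14.

**Step 8.**
What may go wrong: once O8 is free, the lactone carbonyl may shift from O6 to O8 (translactonisation), or prolonged acid may start to remove the O2 silyl group because the O8 ether is hindered.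

Fallback: setting out from 17, the free alcohol is avoided altogether by direct silyl-to-acyl exchange with methacrylic anhydride and catalytic Cu(OTf)2 (CH2Cl2, 0 °C). This is the known one-step conversion of labile silyl ethers into esters, which leaves the tert-butyldiphenylsilyl ether in place. It comes back to the route at 19, and no new compound is made on this way (F0).

## Further compounds

F1 | step 7 | α-carboxy lactone, C11 unassigned (6R,7,8R as in 17) | CC[Si](CC)(CC)O[C@H](C/C(C)=C/CO[Si](c2ccccc2)(c2ccccc2)C(C)(C)C)[C@H]1C(C(=O)O)C(=O)O[C@@H]1/C=C(\C)COC(C)=O
F2 | step 1 | racemic hex-1-en-5-yn-3-ol | C=CC(O)CC#C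
F3 | step 1 | (1S)-1-[(2R)-oxiran-2-yl]but-3-yn-1-ol | O[C@@H](CC#C)[C@H]1CO1
F4 | step 6 | (1E,3R,5E)-7-(tert-butyldiphenylsilyloxy)-5-methyl-3-(triethylsilyloxy)hepta-1,5-dien-1-ylboronic acid pinacol ester | CC[Si](CC)(CC)O[C@H](C/C(C)=C/CO[Si](c1ccccc1)(c1ccccc1)C(C)(C)C)/C=C/B1OC(C)(C)C(C)(C)O1
F0 | step 8 | none | none
A1 | alternative 1 | methyl (2Z,4R,6E)-2-(bromomethyl)-8-(tert-butyldiphenylsilyloxy)-6-methyl-4-(triethylsilyloxy)octa-2,6-dienoate | COC(=O)/C(CBr)=C/[C@H](O[Si](CC)(CC)CC)C/C(C)=C/CO[Si](c1ccccc1)(c1ccccc1)C(C)(C)C
A2 | alternative 1 | (E)-4-acetoxy-3-methylbut-2-enal | CC(=O)OC/C(C)=C/C=O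
A3 | alternative 2 | 2-methylidene-4,6-dienoic acid with C7 and C8 in place (O8 methacrylate, O2 TBDPS ether) | C=C(C)C(=O)O[C@H](C/C(C)=C/CO[Si](c1ccccc1)(c1ccccc1)C(C)(C)C)[C@@H](C(=C)C(=O)O)/C=C/C(C)=C
A4 | alternative 3 | (4R,6E)-8-(tert-butyldiphenylsilyloxy)-6-methyl-4-(triethylsilyloxy)octa-1,2,6-triene | C=C=C[C@H](O[Si](CC)(CC)CC)C/C(C)=C/CO[Si](c1ccccc1)(c1ccccc1)C(C)(C)C
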